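The numbers of this flask stand for no real mixture; the flask was simulated.

At late times Q has left by two routes, to X and to Q.G, and Q.G shares its material with D, so the questions concern how Q was divided.

| setting | gamma | eta |
|---|---|---|
| Q | 1.5 M | 1.5 M |
| G | 1.00 equiv | 2.00 equiv |
| time | 8.0 d | 8.0 d |

    G → E (k1 = 3.6 × 10⁻⁸ s⁻¹)
    Q + G → Q.G (k2 = 5.1 × 10⁻⁶ M⁻¹ s⁻¹)
    Q → X (k3 = 6.0 × 10⁻⁶ s⁻¹)
    Q.G ⇌ D (K4 = 0.62, k4 = 2.6 × 10⁻⁶ s⁻¹)

- which of these there is most of at the end, counted by the Q in it, gamma (Q / Q.G / D / X)
- which of these there is most of at the end, counted by the Q in it, eta (Q / Q.G / D / X)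
- final amount of the leader among these, as a percentage of the Q charged, in gamma
- final amount of the leader among these, as a percentage of the Q charged, in eta

Some given numbers matter little. The constant of G → E hardly counts: at the start of gamma the step to Q.G uses G 210 times as fast as the step to E. The constant of the step to D hardly counts either, as its relaxation half-life in gamma, 1.18 d, is shorter than the 8.0 d allowed. The time is also minor: the step to X by itself leaves 1.58% of Q. The equilibrium constant 0.62 matters directly, as it divides bound Q between Q.G and D, though it leaves X untouched.

The two constants of Q's routes enter as a ratio. Dividing the rate to X by the rate to Q.G removes time and c(Q), leaving the constant of the step to X over that of the step to Q.G times c(G). Hence the capture number a, a selectivity factor: the constant of the step to Q.G times the charged c(Q), over the constant of the step to X, 1.27. With x as X in parts of the Q charged, and the small loss to E neglected, G keeps exp(−a·x) of its own charge.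

In gamma, with the Q remaining neglected, G used equals Q not in X, so x = exp(−a·x). One pass from 0.5 gives 52.9%, so X leads. In eta, the same balance with the doubled charge gives x near 31.8%, so the reckoning puts Q.G at 42.1%, and Q.G leads.

The forecast gives X at 51.8% (50.8% to 52.8%) in gamma, lower than the pass here, and Q.G at 42% (41% to 43%) in eta, holding that “step 4 is nearly equilibrated”.

The flasks give X at 51.8% in gamma and Q.G at 42.1% in eta. In gamma, the steps to X and Q.G ran while Q lasted, X standing at 40.0% after 1.60 d and Q at 2.44% after 4.00 d. Meanwhile D grew, reaching 14.8% after 4.00 d and 18.1% after 8.00 d. At the end of gamma, exp(−a·x) gives 51.8% for G, which stood at 50.4%. In a neighbour flask with 0.600 equiv of G and the same a, X at 65.7% gives 43.4%, and G stood at 42.2%.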